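**Retrosynthetic overview**
- The single ring, the 14-membered carbocycle, is closed last but one: target ⇐ DIBAL-H reduction of the macrocyclic (Z)-enoate ⇐ intramolecular Still–Gennari HWE that forms the ring C1=C2 bond.
- Seco aldehyde–phosphonate ⇐ iminium-catalysed enantioselective conjugate addition of the complete (E)-dienyl side chain, as its trifluoroborate, to an achiral (E)-enal. This sets the only stereocentre of the target (ring C4).
- Enal ⇐ cross-metathesis of a terminal isopropylidene with crotonaldehyde; phosphonate ⇐ alkylation of the Still–Gennari phosphonoacetate with (3E,7Z)-homofarnesyl iodide.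
- (3E,7Z)-Homofarnesyl chain ⇐ nerol (supplies the Z alkene) via neryl bromide, propargyl-dianion alkylation and Zr-catalysed carboalumination/ethylene oxide (sets the E alkene).
- Side-chain trifluoroborate ⇐ prenyl bromide + propynyl Grignard, then hydrozirconation/iodination and Li→B exchange/KHF2.

**Assumptions**
- Nerol, propyne, ethylene oxide, methyl bis(2,2,2-trifluoroethyl)phosphonoacetate, crotonaldehyde, prenyl bromide and 1-propynylmagnesium bromide (THF solution) are taken as commercial.
- Discrete carbon–metal species generated in the flask are numbered as non-isolated intermediates; catalyst-bound species (iminium ions, Ru alkylidenes), O-metal salts awaiting work-up and the HWE oxaphosphetane are not numbered.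
- The phosphonate-bearing carbon of 14, 16 and 25 is an unassigned, base-labile centre (both epimers are carried) that is planarised in step 11.

Step 1
Reactants: 1 nerol [(2Z)-3,7-dimethylocta-2,6-dien-1-ol]
Product: 2 neryl bromide [(2Z)-1-bromo-3,7-dimethylocta-2,6-diene]
Conditions: PBr3 (0.4 equiv), Et2O, −10 °C
Reagents that add atoms: phosphorus tribromide, BrP(Br)Br
Why: Bromination of the primary allylic alcohol with PBr3 (SN2 on the phosphite ester) at low temperature proceeds without allylic transposition or Z→E isomerisation.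

Step 2
Reactants: 2 neryl bromide; 3 propyne
Product: 6 (5Z)-6,10-dimethylundeca-5,9-dien-1-yne, via 1,3-dilithiopropyne 4 (not isolated), via lithium alkynide 5 (not isolated)
Conditions: 3, n-BuLi (2 equiv), TMEDA, Et2O/hexane, 0 °C; then 2, −78 °C → rt; H2O
Reagents that add atoms: none
Why: Propargyl-dianion alkylation: the sp3 terminus of 1,3-dilithiopropyne displaces the primary allylic bromide (SN2, Z geometry retained) and the surviving acetylide is protonated on work-up to give the terminal 1,5-enyne.

Step 3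
Reactants: 6 (5Z)-6,10-dimethylundeca-5,9-dien-1-yne; 7 ethylene oxide
Product: 10 (3E,7Z)-4,8,12-trimethyltrideca-3,7,11-trien-1-ol, via alkenyldimethylalane 8 (not isolated), via lithium alkenylaluminate 9 (not isolated)
Conditions: AlMe3 (2 equiv), Cp2ZrCl2 (0.25 equiv), CH2Cl2, rt; remove excess AlMe3 in vacuo; n-BuLi (1 equiv), hexane/THF, −78 °C; 7, −78 °C → rt; aq. NH4Cl
Reagents that add atoms: trimethylaluminium, C[Al](C)C
Why: Negishi Zr-catalysed carboalumination adds Me–Al syn across the terminal alkyne with Me on the internal carbon (fixing the E trisubstituted alkene), and the derived aluminate opens ethylene oxide with retention of alkene geometry; the trisubstituted alkenes are inert.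

Step 4
Reactants: 10 (3E,7Z)-4,8,12-trimethyltrideca-3,7,11-trien-1-ol
Product: 11 (6Z,10E)-13-iodo-2,6,10-trimethyltrideca-2,6,10-triene
Conditions: I2, PPh3, imidazole, CH2Cl2, 0 °C
Reagents that add atoms: iodine, II
Why: Appel-type iodination: SN2 displacement of the alkoxyphosphonium at the primary carbon under neutral conditions that leave the three alkenes untouched.

Step 5
Reactants: 11 (6Z,10E)-13-iodo-2,6,10-trimethyltrideca-2,6,10-triene; 12 methyl bis(2,2,2-trifluoroethyl)phosphonoacetate
Product: 14 methyl (5E,9Z)-2-[bis(2,2,2-trifluoroethoxy)phosphoryl]-6,10,14-trimethylpentadeca-5,9,13-trienoate, via sodium phosphonoacetate enolate 13 (not isolated)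
Conditions: 12 (2.5 equiv), NaH (2.4 equiv), DMF, 0 °C; then 11, 50 °C
Reagents that add atoms: none
Why: SN2 C-alkylation of the stabilised phosphonoacetate anion by the primary iodide (malonate-type alkylation), excess 12 limiting dialkylation; the new C-2 centre is racemic and is planarised in step 11.

Step 6
Reactants: 14 methyl (5E,9Z)-2-[bis(2,2,2-trifluoroethoxy)phosphoryl]-6,10,14-trimethylpentadeca-5,9,13-trienoate; 15 (E)-crotonaldehyde
Product: 16 methyl (5E,9Z,13E)-2-[bis(2,2,2-trifluoroethoxy)phosphoryl]-6,10-dimethyl-15-oxopentadeca-5,9,13-trienoate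
Conditions: Hoveyda–Grubbs II (5 mol %), 15 (8 equiv), CH2Cl2, 40 °C
Reagents that add atoms: none
Why: Olefin cross-metathesis: the terminal isopropylidene is the least hindered trisubstituted alkene and reacts while the two internal trisubstituted alkenes are spectators, and the enal partner gives the (E)-enal with loss of 2-methylbut-2-ene.

Step 7
Reactants: 17 prenyl bromide (1-bromo-3-methylbut-2-ene); 18 1-propynylmagnesium bromide
Product: 19 6-methylhept-5-en-2-yne
Conditions: CuI (5 mol %), THF, 0 °C → rt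
Reagents that add atoms: none
Why: Copper-catalysed coupling of the alkynyl Grignard with the primary allylic bromide at the unhindered α-carbon (SN2) gives the skipped enyne.

Step 8
Reactants: 19 6-methylhept-5-en-2-yne
Product: 21 (2E)-2-iodo-6-methylhepta-2,5-diene, via alkenylzirconocene chloride 20 (not isolated)
Conditions: Cp2Zr(H)Cl (1.6 equiv), THF, rt → 40 °C; then I2, 0 °C
Reagents that add atoms: iodine, II
Why: Schwartz hydrozirconation adds Zr–H syn and, with excess reagent, equilibrates to the less hindered regioisomer (Zr on the methyl-bearing carbon); iodinolysis with retention gives the (E)-iodide.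

Step 9
Reactants: 21 (2E)-2-iodo-6-methylhepta-2,5-diene
Product: 24 potassium trifluoro[(2Z)-6-methylhepta-2,5-dien-2-yl]borate, via alkenyllithium 22 (not isolated), via lithium alkenyltriisopropoxyborate 23 (not isolated)
Conditions: t-BuLi (2.1 equiv), Et2O, −78 °C; B(OiPr)3, −78 °C → rt; aq. KHF2
Reagents that add atoms: triisopropyl borate, CC(C)OB(OC(C)C)OC(C)C; potassium hydrogen difluoride, F.[F-].[K+]
Why: Iodine–lithium exchange and borylation proceed with retention at the alkenyl carbon and KHF2 gives the crystalline trifluoroborate (recrystallisation removes the minor regioisomer); the descriptor becomes Z only because B ranks below CH3.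

Step 10
Reactants: 16 methyl (5E,9Z,13E)-2-[bis(2,2,2-trifluoroethoxy)phosphoryl]-6,10-dimethyl-15-oxopentadeca-5,9,13-trienoate; 24 potassium trifluoro[(2Z)-6-methylhepta-2,5-dien-2-yl]borate
Product: 25 methyl (5E,9Z,13R,14E)-2-[bis(2,2,2-trifluoroethoxy)phosphoryl]-6,10,14,18-tetramethyl-13-(2-oxoethyl)nonadeca-5,9,14,17-tetraenoate
Conditions: (2S,5S)-5-benzyl-2-tert-butyl-3-methylimidazolidin-4-one·HCl (20 mol %), HF (48% aq., 1.0 equiv), 24 (2.5 equiv), DME (1 M), −20 → 4 °C, polyethylene vessel
Reagents that add atoms: none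
Why: Proposed new method: iminium-catalysed enantioselective conjugate alkenylation with an α-methyl, all-alkyl trisubstituted alkenyltrifluoroborate (closest known reaction type: imidazolidinone/HF-mediated Friedel–Crafts-type conjugate addition of β-aryl vinyl and heteroaryl trifluoroborates to simple enals, which has not been shown for α-branched all-alkyl alkenyl borates or polyene enals); the boron-bearing carbon of 24 attacks C-β of the (E)-iminium of 16, the developing secondary cation is stabilised by hyperconjugation with the electron-rich C–B(ate) bond (which also directs ipso attack and leaves the skipped prenyl alkene untouched), BF3 is lost after least-motion rotation so the alkene geometry is retained (E in the product), HF traps BF3 as KBF4, and the benzyl group of the (2S,5S)-catalyst blocks the Si face so that Re-face attack gives 13R, the same facial sense as the known indole and pyrrole alkylations of crotonaldehyde with this catalyst.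

Step 11
Reactants: 25 methyl (5E,9Z,13R,14E)-2-[bis(2,2,2-trifluoroethoxy)phosphoryl]-6,10,14,18-tetramethyl-13-(2-oxoethyl)nonadeca-5,9,14,17-tetraenoate
Product: 27 methyl (1Z,4R,7Z,11E)-7,11-dimethyl-4-[(2E)-6-methylhepta-2,5-dien-2-yl]cyclotetradeca-1,7,11-triene-1-carboxylate, via potassium phosphonate carbanion 26 (not isolated)
Conditions: K2CO3 (6 equiv), 18-crown-6 (12 equiv), toluene, 1 mM (syringe pump, 12 h), 0 °C → rt
Reagents that add atoms: none
Why: Intramolecular Still–Gennari Horner–Wadsworth–Emmons olefination: the electron-poor trifluoroethyl phosphonate with dissociated K+ collapses from the syn adduct to place the ester cis to the aldehyde-derived CH2 (1Z), which is also the less strained in-ring trans arrangement of the 14-membered ring; high dilution favours cyclisation and the β-stereocentre cannot epimerise.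

Step 12
Reactants: 27 methyl (1Z,4R,7Z,11E)-7,11-dimethyl-4-[(2E)-6-methylhepta-2,5-dien-2-yl]cyclotetradeca-1,7,11-triene-1-carboxylate
Product: 28 [(1Z,4R,7Z,11E)-7,11-dimethyl-4-[(2E)-6-methylhepta-2,5-dien-2-yl]cyclotetradeca-1,7,11-trien-1-yl]methanol (target)
Conditions: DIBAL-H (2.5 equiv), CH2Cl2, −78 °C; Rochelle salt
Reagents that add atoms: none
Why: DIBAL-H 1,2-reduction of the α,β-unsaturated ester gives the allylic alcohol without touching the stereocentre or any of the four alkene geometries.

**Compound list**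
1 | nerol, (2Z)-3,7-dimethylocta-2,6-dien-1-ol | OC/C=C(/C)CCC=C(C)C | starting material
2 | neryl bromide, (2Z)-1-bromo-3,7-dimethylocta-2,6-diene | BrC/C=C(/C)CCC=C(C)C | intermediate
3 | propyne | CC#C | starting material
4 | 1,3-dilithiopropyne | [Li]CC#C[Li] | intermediate (not isolated)
5 | lithium (5Z)-6,10-dimethylundeca-5,9-dien-1-yn-1-ide | [Li]C#CCC/C=C(/C)CCC=C(C)C | intermediate (not isolated)
6 | (5Z)-6,10-dimethylundeca-5,9-dien-1-yne | C#CCC/C=C(/C)CCC=C(C)C | intermediate
7 | ethylene oxide (oxirane) | C1CO1 | starting material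
8 | dimethyl[(1E,5Z)-2,6,10-trimethylundeca-1,5,9-trien-1-yl]alane | C[Al](C)/C=C(\C)CC/C=C(/C)CCC=C(C)C | intermediate (not isolated)
9 | lithium butyl(dimethyl)[(1E,5Z)-2,6,10-trimethylundeca-1,5,9-trien-1-yl]aluminate | [Li+].CCCC[Al-](C)(C)/C=C(\C)CC/C=C(/C)CCC=C(C)C | intermediate (not isolated)
10 | (3E,7Z)-4,8,12-trimethyltrideca-3,7,11-trien-1-ol | OCC/C=C(\C)CC/C=C(/C)CCC=C(C)C | intermediate
11 | (6Z,10E)-13-iodo-2,6,10-trimethyltrideca-2,6,10-triene | ICC/C=C(\C)CC/C=C(/C)CCC=C(C)C | intermediate
12 | methyl bis(2,2,2-trifluoroethyl)phosphonoacetate | COC(=O)CP(=O)(OCC(F)(F)F)OCC(F)(F)F | starting material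
13 | sodium [bis(2,2,2-trifluoroethoxy)phosphoryl](methoxycarbonyl)methanide | [Na+].COC(=O)[CH-]P(=O)(OCC(F)(F)F)OCC(F)(F)F | intermediate (not isolated)
14 | methyl (5E,9Z)-2-[bis(2,2,2-trifluoroethoxy)phosphoryl]-6,10,14-trimethylpentadeca-5,9,13-trienoate (racemic at C-2) | COC(=O)C(CC/C=C(\C)CC/C=C(/C)CCC=C(C)C)P(=O)(OCC(F)(F)F)OCC(F)(F)F | intermediate
15 | (E)-crotonaldehyde | C/C=C/C=O | starting material
16 | methyl (5E,9Z,13E)-2-[bis(2,2,2-trifluoroethoxy)phosphoryl]-6,10-dimethyl-15-oxopentadeca-5,9,13-trienoate (racemic at C-2) | COC(=O)C(CC/C=C(\C)CC/C=C(/C)CC/C=C/C=O)P(=O)(OCC(F)(F)F)OCC(F)(F)F | intermediate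
17 | prenyl bromide, 1-bromo-3-methylbut-2-ene | CC(C)=CCBr | starting material
18 | 1-propynylmagnesium bromide | CC#C[Mg]Br | starting material
19 | 6-methylhept-5-en-2-yne | CC#CCC=C(C)C | intermediate
20 | chlorobis(cyclopentadienyl)[(2E)-6-methylhepta-2,5-dien-2-yl]zirconium | C/C(=C\CC=C(C)C)[Zr](Cl)(C1C=CC=C1)C1C=CC=C1 | intermediate (not isolated)
21 | (2E)-2-iodo-6-methylhepta-2,5-diene | C/C(I)=C\CC=C(C)C | intermediate
22 | [(2Z)-6-methylhepta-2,5-dien-2-yl]lithium | [Li]/C(C)=C/CC=C(C)C | intermediate (not isolated)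
23 | lithium [(2Z)-6-methylhepta-2,5-dien-2-yl]tri(propan-2-yloxy)borate | [Li+].CC(C)O[B-](OC(C)C)(OC(C)C)/C(C)=C/CC=C(C)C | intermediate (not isolated)
24 | potassium trifluoro[(2Z)-6-methylhepta-2,5-dien-2-yl]borate | [K+].F[B-](F)(F)/C(C)=C/CC=C(C)C | intermediate
25 | methyl (5E,9Z,13R,14E)-2-[bis(2,2,2-trifluoroethoxy)phosphoryl]-6,10,14,18-tetramethyl-13-(2-oxoethyl)nonadeca-5,9,14,17-tetraenoate (both C-2 epimers) | CC(C)=CC/C=C(\C)[C@@H](CC=O)CC/C(C)=C\CC/C(C)=C/CCC(C(=O)OC)P(=O)(OCC(F)(F)F)OCC(F)(F)F | intermediate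
26 | potassium salt (C-2 carbanion) of 25 | [K+].CC(C)=CC/C=C(\C)[C@@H](CC=O)CC/C(C)=C\CC/C(C)=C/CC[C-](C(=O)OC)P(=O)(OCC(F)(F)F)OCC(F)(F)F | intermediate (not isolated)
27 | methyl (1Z,4R,7Z,11E)-7,11-dimethyl-4-[(2E)-6-methylhepta-2,5-dien-2-yl]cyclotetradeca-1,7,11-triene-1-carboxylate | CC(C)=CC/C=C(\C)[C@H]1C/C=C(\C(=O)OC)CC/C=C(\C)CC/C=C(/C)CC1 | intermediate
28 | [(1Z,4R,7Z,11E)-7,11-dimethyl-4-[(2E)-6-methylhepta-2,5-dien-2-yl]cyclotetradeca-1,7,11-trien-1-yl]methanol | CC(C)=CC/C=C(\C)[C@H]1C/C=C(\CO)CC/C=C(\C)CC/C=C(/C)CC1 | target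

**Step count**
Total steps: 12. Longest linear sequence: 9 (steps 1–6, then 10–12); steps 7–9 build the side-chain borate.

**Three steps most likely to fail**

Step 10 is the proposed new step. The risks are low nucleophilicity of the α-branched all-alkyl alkenyl borate towards the iminium, protodeboronation by HF, and erosion of ee. The fallback uses known chemistry, a rhodium-catalysed Hayashi–Miyaura asymmetric 1,4-addition, and sets out from iodide 21 and enal 16. Borate 23, made from 21 as in step 9, is hydrolysed with aqueous HCl instead of KHF2 to give [(2Z)-6-methylhepta-2,5-dien-2-yl]boronic acid F1. F1 (2 equiv) is then added to 16 with a base-free hydroxorhodium(I)/chiral diene catalyst (dioxane/H2O, 30 °C, ligand enantiomer that gives 13R; no added base so the aldehyde–phosphonate pair is not triggered). This gives aldehyde 25, where the route is rejoined.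

Step 11 may give oligomers or an eroded Z:E ratio, since intramolecular Still–Gennari closures are less selective than intermolecular ones. The fallback switches to Ando's diaryl phosphonate, the Z-selective HWE reagent class with documented macrocyclisation scope, which changes the whole late-stage series. It sets out from iodide 11. Alkylation of commercial ethyl (diphenoxyphosphoryl)acetate (NaH, DMF) gives ethyl (5E,9Z)-2-(diphenoxyphosphoryl)-6,10,14-trimethylpentadeca-5,9,13-trienoate F2. Cross-metathesis with 15 as in step 6 gives ethyl (5E,9Z,13E)-2-(diphenoxyphosphoryl)-6,10-dimethyl-15-oxopentadeca-5,9,13-trienoate F3. Alkenylation with 24 as in step 10 gives ethyl (5E,9Z,13R,14E)-2-(diphenoxyphosphoryl)-6,10,14,18-tetramethyl-13-(2-oxoethyl)nonadeca-5,9,14,17-tetraenoate F4. Ando-type intramolecular HWE (NaI/DBU or NaH, THF, 0 °C, 1 mM, slow addition) closes the ring to ethyl (1Z,4R,7Z,11E)-7,11-dimethyl-4-[(2E)-6-methylhepta-2,5-dien-2-yl]cyclotetradeca-1,7,11-triene-1-carboxylate F5. DIBAL-H reduction of F5 gives the target 28.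

Step 6 depends on the catalyst discriminating the terminal isopropylidene from the two internal trisubstituted alkenes. The fallback replaces metathesis by the van Tamelen terminal oxidation and a Wittig reaction, setting out from 14. NBS in THF/H2O at 0 °C gives the terminal bromohydrin methyl (5E,9Z)-2-[bis(2,2,2-trifluoroethoxy)phosphoryl]-13-bromo-14-hydroxy-6,10,14-trimethylpentadeca-5,9-dienoate F6. Brief K2CO3/MeOH at 0 °C closes it to the epoxide methyl (5E,9Z)-2-[bis(2,2,2-trifluoroethoxy)phosphoryl]-12-(3,3-dimethyloxiran-2-yl)-6,10-dimethyldodeca-5,9-dienoate F7; the phosphonate sits as its unreactive anion during this treatment. HIO4·2H2O in THF/Et2O cleaves F7 to the aldehyde methyl (5E,9Z)-2-[bis(2,2,2-trifluoroethoxy)phosphoryl]-6,10-dimethyl-13-oxotrideca-5,9-dienoate F8. Wittig reaction of F8 with (triphenylphosphoranylidene)acetaldehyde (toluene, 80 °C) gives enal 16, where the route is rejoined.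

**Further compounds**
F1 | step 10 | [(2Z)-6-methylhepta-2,5-dien-2-yl]boronic acid | OB(O)/C(C)=C/CC=C(C)C
F2 | step 11 | ethyl (5E,9Z)-2-(diphenoxyphosphoryl)-6,10,14-trimethylpentadeca-5,9,13-trienoate | CCOC(=O)C(CC/C=C(\C)CC/C=C(/C)CCC=C(C)C)P(=O)(Oc1ccccc1)Oc1ccccc1
F3 | step 11 | ethyl (5E,9Z,13E)-2-(diphenoxyphosphoryl)-6,10-dimethyl-15-oxopentadeca-5,9,13-trienoate | CCOC(=O)C(CC/C=C(\C)CC/C=C(/C)CC/C=C/C=O)P(=O)(Oc1ccccc1)Oc1ccccc1
F4 | step 11 | ethyl (5E,9Z,13R,14E)-2-(diphenoxyphosphoryl)-6,10,14,18-tetramethyl-13-(2-oxoethyl)nonadeca-5,9,14,17-tetraenoate | CC(C)=CC/C=C(\C)[C@@H](CC=O)CC/C(C)=C\CC/C(C)=C/CCC(C(=O)OCC)P(=O)(Oc1ccccc1)Oc1ccccc1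
F5 | step 11 | ethyl (1Z,4R,7Z,11E)-7,11-dimethyl-4-[(2E)-6-methylhepta-2,5-dien-2-yl]cyclotetradeca-1,7,11-triene-1-carboxylate | CC(C)=CC/C=C(\C)[C@H]1C/C=C(\C(=O)OCC)CC/C=C(\C)CC/C=C(/C)CC1
F6 | step 6 | methyl (5E,9Z)-2-[bis(2,2,2-trifluoroethoxy)phosphoryl]-13-bromo-14-hydroxy-6,10,14-trimethylpentadeca-5,9-dienoate | COC(=O)C(CC/C=C(\C)CC/C=C(/C)CCC(Br)C(C)(C)O)P(=O)(OCC(F)(F)F)OCC(F)(F)F
F7 | step 6 | methyl (5E,9Z)-2-[bis(2,2,2-trifluoroethoxy)phosphoryl]-12-(3,3-dimethyloxiran-2-yl)-6,10-dimethyldodeca-5,9-dienoate | COC(=O)C(CC/C=C(\C)CC/C=C(/C)CCC1OC1(C)C)P(=O)(OCC(F)(F)F)OCC(F)(F)F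
F8 | step 6 | methyl (5E,9Z)-2-[bis(2,2,2-trifluoroethoxy)phosphoryl]-6,10-dimethyl-13-oxotrideca-5,9-dienoate | COC(=O)C(CC/C=C(\C)CC/C=C(/C)CCC=O)P(=O)(OCC(F)(F)F)OCC(F)(F)F
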